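**Retrosynthetic overview**
1. The butenolide is the oxidation product of a 3-furyl group (singlet oxygen, then NaBH4). The (R)-carbinol comes from asymmetric hydrogenation of a furyl β-keto ester, and the Z hydroxymethyl alkene from a Wittig reaction of an α-alkoxy ketone with the furyl-carbinol ylide.
2. The trimethylcyclohexene is built last among the carbocycles, on the complete chain. The acyclic polyene (from geranyl acetate) ends in a Me2C=C(Br)– unit, which is joined through its lithium derivative to ethyl 5-oxohexanoate to give a 6-alkenyl-6-methyl δ-lactone.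
3. Key disconnection: ring bond C5–C6 (ring CH2 to the gem-dimethyl carbon) by Ireland–Claisen rearrangement of the lactone enolate. The temporary carboxyl group on C5 is then removed by Barton decarboxylation.
4. Enabling feature: in the 2,6,6-trimethylcyclohex-1-ene ring the quaternary C6 is allylic to the tetrasubstituted C1=C2 bond. With CO2H on C5, the C5–C6 bond is therefore the σ bond of a γ,δ-unsaturated acid (Claisen retron), and C2 (the methyl-bearing alkene carbon) is the former lactone carbinol carbon.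
5. Ring order: furan (bought) → δ-lactone (temporary, step 13) → cyclohexene (step 14) → butenolide (from the furan, steps 16 and 17).

Key step: step 14

Remark: the target is read as the 1R carbinol with the 3Z (hydroxymethyl-bearing) and 7E alkenes. Commercial geranyl acetate is taken as the pure 2E isomer, and intermediates 21–26 are carried as epimer mixtures at a center that the route later erases.

**Route**

Step 1
Reactants: 1 geranyl acetate
Product: 2 (2E)-6,7-dibromo-3,7-dimethyloct-2-en-1-yl acetate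
Conditions: Br2 (1.0 equiv), CH2Cl2, −78 °C, dark
Reagents that add atoms: bromine, BrBr
Why: Electrophilic anti addition of bromine (alkene bromination via the bromonium ion) should occur at the electron-richer 6,7-alkene because the allylic acetate deactivates the 2,3-alkene; the C6 stereocenter forms racemic and disappears in step 2.

Step 2
Reactants: 2 dibromo acetate
Product: 4 (2E)-6-bromo-3,7-dimethylocta-2,6-dien-1-ol, via dibromo alcohol 3 (not isolated)
Conditions: KOH (4 equiv), EtOH, 0 °C → 78 °C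
Reagents that add atoms: none
Why: Saponification of the acetate is followed by E2 dehydrobromination in which the C6–H, acidified by its own bromine, is lost anti to the tertiary bromide to give the tetrasubstituted bromoalkene (the classical dibromide route to 2-bromoalk-2-enes), and no stereocenter remains.

Step 3
Reactants: 4 bromo dienol
Product: 5 (2E)-1,6-dibromo-3,7-dimethylocta-2,6-diene
Conditions: CBr4, PPh3, CH2Cl2, 0 °C
Reagents that add atoms: tetrabromomethane, BrC(Br)(Br)Br
Why: The Appel reaction is an SN2 displacement at the primary allylic carbon that leaves the 2E alkene and the inert vinyl bromide untouched.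

Step 4
Reactants: 6 ethyl 4-chloro-3-oxobutanoate; 7 (4-methoxyphenyl)methanol
Product: 8 ethyl 4-[(4-methoxyphenyl)methoxy]-3-oxobutanoate
Conditions: NaH (2.2 equiv), THF, 0 °C → rt; aq. NH4Cl
Reagents that add atoms: none
Why: Williamson-type displacement of the chloride by the 4-methoxybenzyl alkoxide proceeds on the sodium enolate of the β-keto ester, which protects the active methylene during the substitution.

Step 5
Reactants: 8 PMB keto ester; 5 allylic bromide
Product: 9 ethyl (4E)-8-bromo-2-{[(4-methoxyphenyl)methoxy]acetyl}-5,9-dimethyldeca-4,8-dienoate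
Conditions: NaH, THF, 0 °C; then 5, rt
Reagents that add atoms: none
Why: Acetoacetic-ester alkylation, in which the stabilised sodium enolate displaces the primary allylic bromide by SN2 with retention of alkene geometry; the new C2 stereocenter is racemic and is removed in step 6.

Step 6
Reactants: 9 alkylated β-keto ester
Product: 10 (5E)-9-bromo-1-[(4-methoxyphenyl)methoxy]-6,10-dimethylundeca-5,9-dien-2-one
Conditions: LiCl, DMSO/H2O, 140 °C
Reagents that add atoms: none
Why: Krapcho dealkoxycarbonylation (chloride dealkylation, loss of CO2, protonation) gives the α-alkoxy ketone under neutral conditions that spare the vinyl bromide and the PMB ether.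

Step 7
Reactants: 11 ethyl 3-(furan-3-yl)-3-oxopropanoate
Product: 12 ethyl (3R)-3-(furan-3-yl)-3-hydroxypropanoate
Conditions: H2 (50 atm), RuCl2[(S)-BINAP] (0.5 mol %), EtOH, 60 °C
Reagents that add atoms: none
Why: Noyori asymmetric hydrogenation of the β-keto ester through its ruthenium chelate; the (S)-BINAP ligand is expected, by analogy with aryl β-keto esters, to deliver hydrogen to the face that gives the R carbinol.

Step 8
Reactants: 12 hydroxy ester
Product: 13 ethyl (3R)-3-[(tert-butyldimethylsilyl)oxy]-3-(furan-3-yl)propanoate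
Conditions: TBSCl, imidazole, DMF, rt
Reagents that add atoms: tert-butyl(chloro)dimethylsilane, CC(C)(C)[Si](C)(C)Cl
Why: Imidazole-promoted silylation of the secondary alcohol blocks it through the organometallic steps without touching the stereocenter.

Step 9
Reactants: 13 silyloxy ester
Product: 14 (3R)-3-[(tert-butyldimethylsilyl)oxy]-3-(furan-3-yl)propan-1-ol
Conditions: i-Bu2AlH (2.5 equiv), CH2Cl2, −78 → 0 °C; aq. potassium sodium tartrate
Reagents that add atoms: none
Why: Hydride reduction of the ester to the primary alcohol, to which the silyl ether and the furan are inert.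

Step 10
Reactants: 14 primary alcohol
Product: 15 tert-butyl{[(1R)-1-(furan-3-yl)-3-iodopropyl]oxy}dimethylsilane
Conditions: I2, PPh3, imidazole, CH2Cl2, 0 °C
Reagents that add atoms: iodine, [I][I]
Why: Appel-type iodination through the alkoxyphosphonium iodide (SN2 at the primary carbon).

Step 11
Reactants: 15 primary iodide
Product: 16 {(3R)-3-[(tert-butyldimethylsilyl)oxy]-3-(furan-3-yl)propyl}(triphenyl)phosphonium iodide
Conditions: PPh3, i-Pr2NEt (cat.), MeCN, 70 °C
Reagents that add atoms: triphenylphosphine, c1ccccc1P(c1ccccc1)c1ccccc1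
Why: SN2 quaternisation of triphenylphosphine by the primary iodide gives the Wittig salt.

Step 12
Reactants: 16 phosphonium iodide; 10 α-alkoxy ketone
Product: 18 tert-butyl{[(1R,3Z,7E)-11-bromo-1-(furan-3-yl)-4-{[(4-methoxyphenyl)methoxy]methyl}-8,12-dimethyltrideca-3,7,11-trien-1-yl]oxy}dimethylsilane, via phosphorus ylide 17 (not isolated)
Conditions: NaN(SiMe3)2, THF, −78 → 0 °C; then 10, −78 °C → rt
Reagents that add atoms: none
Why: Wittig olefination of a non-stabilised ylide with an α-alkoxy ketone, a combination known to place the alkoxymethyl group cis to the ylide-derived chain, which sets the 3Z geometry while the vinyl bromide does not react.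

Step 13
Reactants: 18 bromo triene; 19 ethyl 5-oxohexanoate
Product: 22 6-methyl-6-[(6E,10Z,13R)-13-[(tert-butyldimethylsilyl)oxy]-13-(furan-3-yl)-10-{[(4-methoxyphenyl)methoxy]methyl}-2,6-dimethyltrideca-2,6,10-trien-3-yl]oxan-2-one, via alkenyllithium 20 (not isolated), via lithium alkoxide 21 (not isolated)
Conditions: t-BuLi (2.0 equiv), THF, −78 °C; CeCl3, −78 °C; then 19, −78 °C → rt; aq. NH4Cl
Reagents that add atoms: none
Why: Bromine–lithium exchange, transmetalation to the less basic organocerium reagent (to suppress enolisation), chemoselective 1,2-addition to the ketone and lactonisation of the tertiary alkoxide onto the ester; the new quaternary carbinol center forms without control, which is harmless because it becomes sp2 in step 14.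

Step 14
Reactants: 22 alkenyl δ-lactone
Product: 25 2,2,4-trimethyl-3-[(3E,7Z,10R)-10-[(tert-butyldimethylsilyl)oxy]-10-(furan-3-yl)-7-{[(4-methoxyphenyl)methoxy]methyl}-3-methyldeca-3,7-dien-1-yl]cyclohex-3-ene-1-carboxylic acid, via ketene silyl acetal 23 (not isolated), via trimethylsilyl ester 24 (not isolated)
Conditions: LiN(i-Pr)2, THF, −78 °C; Me3SiCl, −78 °C → rt; toluene, 100 °C; then H2O/THF, rt
Reagents that add atoms: none
Why: LiN(i-Pr)2 removes a proton from the only acidic position, the lactone α-CH2, and Me3SiCl traps the enolate as the cyclic ketene silyl acetal 23, in which the O–C(allyl) bond and the exocyclic tetrasubstituted alkene complete the 1,5-diene of an Ireland–Claisen rearrangement. On heating, a concerted suprafacial [3,3]-sigmatropic shift joins the ketene-acetal carbon (future C5) to the Me2C= terminus (future C6) while the tertiary allylic C–O bond breaks, which creates the gem-dimethyl quaternary carbon and places the double bond regiospecifically in the tetrasubstituted C1=C2 position. The cyclohexene is closed by the sigmatropic shift itself, the six-membered lactone being exchanged for the six-membered carbocycle through the boat-like six-centre transition state that the three-carbon tether enforces; the closest known reaction type is the Claisen rearrangement of silyl enolates of 6-alkenyl δ-valerolactones to cyclohex-3-ene-1-carboxylic acids. The one new stereocenter, the carboxyl-bearing C5, is not controlled and need not be, because step 15 removes it, and both epimers of 22 converge since their carbinol carbon becomes sp2. The step needs only regio- and chemoselectivity: the reacting termini are fixed by the single ketene-acetal/O-allyl pair, and kinetic enolisation at −78 °C leaves the furan, the silyl ether and the PMB ether untouched, while C=O formation and relief of the crowded tertiary allylic ester drive the shift.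

Step 15
Reactants: 25 cyclohexenecarboxylic acid
Product: 27 tert-butyl{[(1R,3Z,7E)-1-(furan-3-yl)-4-{[(4-methoxyphenyl)methoxy]methyl}-8-methyl-10-(2,6,6-trimethylcyclohex-1-en-1-yl)deca-3,7-dien-1-yl]oxy}dimethylsilane, via thiohydroxamate ester 26 (not isolated)
Conditions: 1-hydroxypyridine-2(1H)-thione, DCC, DMAP (cat.), CH2Cl2, rt, dark; then t-BuSH (excess), hν (visible), rt
Reagents that add atoms: none
Why: Barton decarboxylation, in which the thiohydroxamate ester fragments in a radical chain to CO2 and the secondary ring radical that abstracts hydrogen from t-BuSH, so that the uncontrolled C5 center is erased and both epimers of 25 give one compound.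

Step 16
Reactants: 27 furan
Product: 29 4-[(1R,3Z,7E)-1-[(tert-butyldimethylsilyl)oxy]-4-{[(4-methoxyphenyl)methoxy]methyl}-8-methyl-10-(2,6,6-trimethylcyclohex-1-en-1-yl)deca-3,7-dien-1-yl]-5-hydroxyfuran-2(5H)-one, via endoperoxide 28 (not isolated)
Conditions: O2, tetraphenylporphyrin (cat.), i-Pr2NEt, CH2Cl2, hν (visible), −78 °C
Reagents that add atoms: dioxygen (as singlet oxygen), O=O
Why: Singlet oxygen adds [4+2] to the furan much faster than it undergoes the ene reaction with the alkenes at −78 °C, and the hindered base removes the bridgehead proton remote from the bulky silyloxyalkyl group (Kornblum–DeLaMare fragmentation) to give the 4-substituted 5-hydroxybutenolide; the hemiacetal center forms as a mixture and is removed in step 17.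

Step 17
Reactants: 29 hydroxybutenolide
Product: 31 4-[(1R,3Z,7E)-1-[(tert-butyldimethylsilyl)oxy]-4-{[(4-methoxyphenyl)methoxy]methyl}-8-methyl-10-(2,6,6-trimethylcyclohex-1-en-1-yl)deca-3,7-dien-1-yl]furan-2(5H)-one, via hydroxy acid 30 (not isolated)
Conditions: NaBH4, EtOH, 0 °C; then aq. HCl (pH 3), rt
Reagents that add atoms: none
Why: NaBH4 reduces the aldehyde of the ring-opened formyl carboxylate tautomer, and the resulting cis γ-hydroxy acid relactonises on acidification to the 4-substituted furan-2(5H)-one.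

Step 18
Reactants: 31 PMB-protected butenolide
Product: 32 4-[(1R,3Z,7E)-1-[(tert-butyldimethylsilyl)oxy]-4-(hydroxymethyl)-8-methyl-10-(2,6,6-trimethylcyclohex-1-en-1-yl)deca-3,7-dien-1-yl]furan-2(5H)-one
Conditions: DDQ, CH2Cl2/pH 7 buffer, 0 °C
Reagents that add atoms: none
Why: Oxidative cleavage of the electron-rich PMB ether by DDQ (hydride abstraction, then hydrolysis of the oxocarbenium ion) frees the primary allylic alcohol without touching the silyl ether or the butenolide.

Step 19
Reactants: 32 silyl ether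
Product: 33 4-[(1R,3Z,7E)-1-hydroxy-4-(hydroxymethyl)-8-methyl-10-(2,6,6-trimethylcyclohex-1-en-1-yl)deca-3,7-dien-1-yl]furan-2(5H)-one
Conditions: HF·pyridine, pyridine, THF, 0 °C → rt
Reagents that add atoms: none
Why: Fluoride-mediated desilylation under buffered, non-basic conditions spares the base-sensitive butenolide and the alkenes and leaves the R stereocenter unchanged.

**Compound list**
1 | (2E)-3,7-dimethylocta-2,6-dien-1-yl acetate (geranyl acetate) | CC(C)=CCC/C(C)=C/COC(C)=O | starting material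
2 | (2E)-6,7-dibromo-3,7-dimethyloct-2-en-1-yl acetate (racemic at C6) | CC(C)(Br)C(Br)CC/C(C)=C/COC(C)=O | intermediate
3 | (2E)-6,7-dibromo-3,7-dimethyloct-2-en-1-ol (racemic at C6) | CC(C)(Br)C(Br)CC/C(C)=C/CO | intermediate
4 | (2E)-6-bromo-3,7-dimethylocta-2,6-dien-1-ol | CC(C)=C(Br)CC/C(C)=C/CO | intermediate
5 | (2E)-1,6-dibromo-3,7-dimethylocta-2,6-diene | CC(C)=C(Br)CC/C(C)=C/CBr | intermediate
6 | ethyl 4-chloro-3-oxobutanoate | CCOC(=O)CC(=O)CCl | starting material
7 | (4-methoxyphenyl)methanol | COc1ccc(CO)cc1 | starting material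
8 | ethyl 4-[(4-methoxyphenyl)methoxy]-3-oxobutanoate | CCOC(=O)CC(=O)COCc1ccc(OC)cc1 | intermediate
9 | ethyl (4E)-8-bromo-2-{[(4-methoxyphenyl)methoxy]acetyl}-5,9-dimethyldeca-4,8-dienoate (racemic at C2) | CCOC(=O)C(C/C=C(\C)CCC(Br)=C(C)C)C(=O)COCc1ccc(OC)cc1 | intermediate
10 | (5E)-9-bromo-1-[(4-methoxyphenyl)methoxy]-6,10-dimethylundeca-5,9-dien-2-one | COc1ccc(COCC(=O)CC/C=C(\C)CCC(Br)=C(C)C)cc1 | intermediate
11 | ethyl 3-(furan-3-yl)-3-oxopropanoate | CCOC(=O)CC(=O)c1ccoc1 | starting material
12 | ethyl (3R)-3-(furan-3-yl)-3-hydroxypropanoate | CCOC(=O)C[C@@H](O)c1ccoc1 | intermediate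
13 | ethyl (3R)-3-[(tert-butyldimethylsilyl)oxy]-3-(furan-3-yl)propanoate | CCOC(=O)C[C@@H](O[Si](C)(C)C(C)(C)C)c1ccoc1 | intermediate
14 | (3R)-3-[(tert-butyldimethylsilyl)oxy]-3-(furan-3-yl)propan-1-ol | OCC[C@@H](O[Si](C)(C)C(C)(C)C)c1ccoc1 | intermediate
15 | tert-butyl{[(1R)-1-(furan-3-yl)-3-iodopropyl]oxy}dimethylsilane | ICC[C@@H](O[Si](C)(C)C(C)(C)C)c1ccoc1 | intermediate
16 | {(3R)-3-[(tert-butyldimethylsilyl)oxy]-3-(furan-3-yl)propyl}(triphenyl)phosphonium iodide | [I-].c1ccccc1[P+](c1ccccc1)(c1ccccc1)CC[C@@H](O[Si](C)(C)C(C)(C)C)c1ccoc1 | intermediate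
17 | {(3R)-3-[(tert-butyldimethylsilyl)oxy]-3-(furan-3-yl)propylidene}(triphenyl)phosphorane (ylide of 16) | c1ccccc1P(c1ccccc1)(c1ccccc1)=CC[C@@H](O[Si](C)(C)C(C)(C)C)c1ccoc1 | intermediate
18 | tert-butyl{[(1R,3Z,7E)-11-bromo-1-(furan-3-yl)-4-{[(4-methoxyphenyl)methoxy]methyl}-8,12-dimethyltrideca-3,7,11-trien-1-yl]oxy}dimethylsilane | CC(C)=C(Br)CC/C(C)=C/CC/C(=C/C[C@@H](O[Si](C)(C)C(C)(C)C)c1ccoc1)COCc1ccc(OC)cc1 | intermediate
19 | ethyl 5-oxohexanoate | CCOC(=O)CCCC(C)=O | starting material
20 | alkenyllithium of 18 (Li in place of Br at C11) | CC(C)=C([Li])CC/C(C)=C/CC/C(=C/C[C@@H](O[Si](C)(C)C(C)(C)C)c1ccoc1)COCc1ccc(OC)cc1 | intermediate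
21 | ethyl 5-hydroxy-5-methylhexanoate carrying on C5 the alkenyl group of 20, drawn as its lithium alkoxide (both C5 epimers) | CCOC(=O)CCCC(C)(O[Li])C(=C(C)C)CC/C(C)=C/CC/C(=C/C[C@@H](O[Si](C)(C)C(C)(C)C)c1ccoc1)COCc1ccc(OC)cc1 | intermediate
22 | 6-methyl-6-[(6E,10Z,13R)-13-[(tert-butyldimethylsilyl)oxy]-13-(furan-3-yl)-10-{[(4-methoxyphenyl)methoxy]methyl}-2,6-dimethyltrideca-2,6,10-trien-3-yl]oxan-2-one (both C6 epimers) | O=C1CCCC(C)(O1)C(=C(C)C)CC/C(C)=C/CC/C(=C/C[C@@H](O[Si](C)(C)C(C)(C)C)c2ccoc2)COCc3ccc(OC)cc3 | intermediate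
23 | ketene trimethylsilyl acetal of 22 (2-alkenyl-2-methyl-6-[(trimethylsilyl)oxy]-3,4-dihydro-2H-pyran) | C[Si](C)(C)OC1=CCCC(C)(O1)C(=C(C)C)CC/C(C)=C/CC/C(=C/C[C@@H](O[Si](C)(C)C(C)(C)C)c2ccoc2)COCc3ccc(OC)cc3 | intermediate
24 | trimethylsilyl ester of 25 | C[Si](C)(C)OC(=O)C1CCC(C)=C(CC/C(C)=C/CC/C(=C/C[C@@H](O[Si](C)(C)C(C)(C)C)c2ccoc2)COCc3ccc(OC)cc3)C1(C)C | intermediate
25 | 2,2,4-trimethyl-3-[(3E,7Z,10R)-10-[(tert-butyldimethylsilyl)oxy]-10-(furan-3-yl)-7-{[(4-methoxyphenyl)methoxy]methyl}-3-methyldeca-3,7-dien-1-yl]cyclohex-3-ene-1-carboxylic acid (both C1 epimers) | OC(=O)C1CCC(C)=C(CC/C(C)=C/CC/C(=C/C[C@@H](O[Si](C)(C)C(C)(C)C)c2ccoc2)COCc3ccc(OC)cc3)C1(C)C | intermediate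
26 | 2-thioxopyridin-1(2H)-yl ester of 25 (Barton ester) | S=C1C=CC=CN1OC(=O)C2CCC(C)=C(CC/C(C)=C/CC/C(=C/C[C@@H](O[Si](C)(C)C(C)(C)C)c3ccoc3)COCc4ccc(OC)cc4)C2(C)C | intermediate
27 | tert-butyl{[(1R,3Z,7E)-1-(furan-3-yl)-4-{[(4-methoxyphenyl)methoxy]methyl}-8-methyl-10-(2,6,6-trimethylcyclohex-1-en-1-yl)deca-3,7-dien-1-yl]oxy}dimethylsilane | CC1=C(CC/C(C)=C/CC/C(=C/C[C@@H](O[Si](C)(C)C(C)(C)C)c2ccoc2)COCc3ccc(OC)cc3)C(C)(C)CCC1 | intermediate
28 | furan endoperoxide of 27 (2,3,7-trioxabicyclo[2.2.1]hept-5-ene carrying the side chain on C5) | CC1=C(CC/C(C)=C/CC/C(=C/C[C@@H](O[Si](C)(C)C(C)(C)C)C2=CC3OOC2O3)COCc4ccc(OC)cc4)C(C)(C)CCC1 | intermediate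
29 | 4-[(1R,3Z,7E)-1-[(tert-butyldimethylsilyl)oxy]-4-{[(4-methoxyphenyl)methoxy]methyl}-8-methyl-10-(2,6,6-trimethylcyclohex-1-en-1-yl)deca-3,7-dien-1-yl]-5-hydroxyfuran-2(5H)-one (both C5 epimers) | CC1=C(CC/C(C)=C/CC/C(=C/C[C@@H](O[Si](C)(C)C(C)(C)C)C2=CC(=O)OC2O)COCc3ccc(OC)cc3)C(C)(C)CCC1 | intermediate
30 | 4-hydroxy-3-(side chain)but-2-enoic acid from ring opening and reduction of 29 (CO2H and CH2OH cis) | CC1=C(CC/C(C)=C/CC/C(=C/C[C@@H](O[Si](C)(C)C(C)(C)C)C(/CO)=C/C(O)=O)COCc2ccc(OC)cc2)C(C)(C)CCC1 | intermediate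
31 | 4-[(1R,3Z,7E)-1-[(tert-butyldimethylsilyl)oxy]-4-{[(4-methoxyphenyl)methoxy]methyl}-8-methyl-10-(2,6,6-trimethylcyclohex-1-en-1-yl)deca-3,7-dien-1-yl]furan-2(5H)-one | CC1=C(CC/C(C)=C/CC/C(=C/C[C@@H](O[Si](C)(C)C(C)(C)C)C2=CC(=O)OC2)COCc3ccc(OC)cc3)C(C)(C)CCC1 | intermediate
32 | 4-[(1R,3Z,7E)-1-[(tert-butyldimethylsilyl)oxy]-4-(hydroxymethyl)-8-methyl-10-(2,6,6-trimethylcyclohex-1-en-1-yl)deca-3,7-dien-1-yl]furan-2(5H)-one | CC1=C(CC/C(C)=C/CC/C(=C/C[C@@H](O[Si](C)(C)C(C)(C)C)C2=CC(=O)OC2)CO)C(C)(C)CCC1 | intermediate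
33 | 4-[(1R,3Z,7E)-1-hydroxy-4-(hydroxymethyl)-8-methyl-10-(2,6,6-trimethylcyclohex-1-en-1-yl)deca-3,7-dien-1-yl]furan-2(5H)-one | CC1=C(CC/C(C)=C/CC/C(=C/C[C@@H](O)C2=CC(=O)OC2)CO)C(C)(C)CCC1 | target

**Step count**
Total steps: 19. Longest linear sequence: 13 steps (steps 1–3, 5, 6 and 12–19; the branch through steps 7–11 and 12–19 is equally long).

**Steps most likely to fail**

1. Step 14. The boat transition state is congested (fully substituted allyl terminus, quaternary carbinol carbon). The [3,3] shift may therefore be slower than ionisation of the tertiary allylic C–O bond of the ketene acetal (elimination to dienes) or than hydrolytic return to the lactone. The fallback sets out from 18 and comes back at 27, and makes the same C5–C6 ring bond by a thermal 6π-electrocyclisation. Ethyl but-2-ynoate is hydroiodinated (NaI, AcOH, 110 °C) to ethyl (2Z)-3-iodobut-2-enoate F1. Compound 18 is lithiated (t-BuLi, THF, −78 °C), transmetalated with ZnCl2 and coupled with F1 under Pd(PPh3)4 catalysis (Negishi coupling) to the (2Z)-dienoate F2. Reduction with i-Bu2AlH gives the (2Z)-dienol F3, MnO2 the (2Z)-dienal F4 (in equilibrium with its 2H-pyran valence isomer), and Ph3P=CH2 the (Z)-triene F5. In toluene at 110 °C, F5 should close between its Me2C= and =CH2 termini by disrotatory 6π-electrocyclisation to the cyclohexa-1,3-diene F6. Diimide (from 2-nitrobenzenesulfonohydrazide and Et3N) should then saturate only the disubstituted ring alkene and give 27.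

2. Step 15. After loss of CO2, the secondary ring radical is homoallylic to the ring alkene through the quaternary carbon. It may undergo 3-exo closure and reopening (a 1,2-alkenyl shift with ring contraction) before hydrogen-atom transfer, and thiyl radicals may erode the Z alkene. The fallback sets out from 25 and comes back at 27 without free radicals. LiAlH4 (THF, 0 °C) reduces the acid to the primary alcohol F7, Dess–Martin periodinane (NaHCO3, CH2Cl2) oxidises it to the aldehyde F8, and stoichiometric RhCl(PPh3)3 (toluene, 110 °C, Tsuji–Wilkinson decarbonylation through acyl- and alkyl-rhodium intermediates) removes the formyl carbon to give 27.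

3. Step 13. Proton transfer from the enolisable methyl ketone to the hindered alkenyl metal may compete with 1,2-addition, and the tertiary alkoxide may lactonise incompletely. The fallback sets out from 18 and comes back at 22, and lets a small, weakly basic methyl nucleophile make the carbinol. The alkenyllithium from 18 (t-BuLi, THF, −78 °C) is acylated with glutaric anhydride to the 5-oxo acid F9. MeCeCl2 (from MeLi and CeCl3, 2.2 equiv, THF, −78 °C) adds to the ketone to give the hydroxy acid F10, which is lactonised (DCC, DMAP, CH2Cl2) to 22.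

**Further compounds**
F1 | step 14 | ethyl (2Z)-3-iodobut-2-enoate | CCOC(=O)/C=C(/C)I
F2 | step 14 | ethyl (2Z)-dienoate: 18 with Br replaced by (Z)-C(CH3)=CH–CO2Et | CCOC(=O)/C=C(/C)C(=C(C)C)CC/C(C)=C/CC/C(=C/C[C@@H](O[Si](C)(C)C(C)(C)C)c1ccoc1)COCc1ccc(OC)cc1
F3 | step 14 | (2Z)-dienol: F2 with CO2Et reduced to CH2OH | OC/C=C(/C)C(=C(C)C)CC/C(C)=C/CC/C(=C/C[C@@H](O[Si](C)(C)C(C)(C)C)c1ccoc1)COCc1ccc(OC)cc1
F4 | step 14 | (2Z)-dienal: F3 oxidised to CHO | O=C/C=C(/C)C(=C(C)C)CC/C(C)=C/CC/C(=C/C[C@@H](O[Si](C)(C)C(C)(C)C)c1ccoc1)COCc1ccc(OC)cc1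
F5 | step 14 | (Z)-triene: F4 with CHO converted to CH=CH2 | C=C/C=C(/C)C(=C(C)C)CC/C(C)=C/CC/C(=C/C[C@@H](O[Si](C)(C)C(C)(C)C)c1ccoc1)COCc1ccc(OC)cc1
F6 | step 14 | cyclohexa-1,3-diene: 3,4-didehydro analogue of 27 (2,6,6-trimethylcyclohexa-1,3-dien-1-yl ring) | CC1=C(CC/C(C)=C/CC/C(=C/C[C@@H](O[Si](C)(C)C(C)(C)C)c2ccoc2)COCc3ccc(OC)cc3)C(C)(C)CC=C1
F7 | step 15 | primary alcohol: 25 with CO2H reduced to CH2OH (both epimers) | OCC1CCC(C)=C(CC/C(C)=C/CC/C(=C/C[C@@H](O[Si](C)(C)C(C)(C)C)c2ccoc2)COCc3ccc(OC)cc3)C1(C)C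
F8 | step 15 | aldehyde: 25 with CO2H replaced by CHO (both epimers) | O=CC1CCC(C)=C(CC/C(C)=C/CC/C(=C/C[C@@H](O[Si](C)(C)C(C)(C)C)c2ccoc2)COCc3ccc(OC)cc3)C1(C)C
F9 | step 13 | 5-oxo acid: 18 with Br replaced by C(=O)CH2CH2CH2CO2H | OC(=O)CCCC(=O)C(=C(C)C)CC/C(C)=C/CC/C(=C/C[C@@H](O[Si](C)(C)C(C)(C)C)c1ccoc1)COCc1ccc(OC)cc1
F10 | step 13 | 5-hydroxy-5-methyl acid (seco acid of 22; both C5 epimers) | OC(=O)CCCC(C)(O)C(=C(C)C)CC/C(C)=C/CC/C(=C/C[C@@H](O[Si](C)(C)C(C)(C)C)c1ccoc1)COCc1ccc(OC)cc1
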